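**Plan**

The side chain is numbered C1' (OCH2) to C8' (=CH2). Retrosynthetic cuts, in order: the silyl group on O4'; the C6'–OOH bond (singlet-oxygen ene reaction of a prenyl terminus C6'=C7'); the C1'–O ether bond to coumarin C4 (Mitsunobu); C1'–C2' together with C3'–CH3 (methylalumination and formaldehyde capture); C3'–C4' (acetylide plus Weinreb amide).
Enabling feature: the E-alkene C2'=C3' carries a methyl on C3' and the oxygenated C1' methylene on C2', cis to each other. This is the imprint of syn CH3–Al addition across a terminal C2'≡C3' alkyne followed by one-carbon capture at C2'.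
Forward: the chain is joined C3'–C4' first, then C3'–CH3 and C1'–C2' in one flask, then C1'–O. The only ring made is the pyranone ring of the coumarin, closed separately (step 7) before the union.
Stereochemistry: C4' (S) comes from a catalyst-controlled Noyori transfer hydrogenation of the ynone; the E geometry from the syn-carbometalation mechanism; C6' (S) from an unselective Schenck ene reaction followed by epimer separation.

Key step: step 6

Remark: singlet oxygen is not expected to distinguish the faces of the remote prenyl alkene, so step 9 should give both C6' epimers and the 6'S isomer (4',6'-anti) is secured by separation; its assignment would rest on 13C analysis of the acetonide of the derived 1,3-diol.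

**Route**

Step 1
Reactants: 1 pyroterebic acid (4-methylpent-3-enoic acid)
Product: 3 Weinreb amide N-methoxy-N,4-dimethylpent-3-enamide, via acylimidazole 2 (not isolated)
Conditions: CDI, CH2Cl2, 0 °C → rt; then MeNH(OMe)·HCl, rt
Reagents that add atoms: N,O-dimethylhydroxylamine hydrochloride, CNOC.Cl
Why: Carbonyldiimidazole converts the acid into acylimidazole 2 under neutral conditions that should not move the β,γ-double bond into conjugation, and aminolysis by the hydroxylamine gives the Weinreb amide (standard amide coupling).

Step 2
Reactants: 3 Weinreb amide N-methoxy-N,4-dimethylpent-3-enamide; 4 ethynyltrimethylsilane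
Product: 7 ynone 6-methyl-1-(trimethylsilyl)hept-5-en-1-yn-3-one, via lithium (trimethylsilyl)acetylide 5 (not isolated), via lithium hemiaminal adduct 6 (not isolated)
Conditions: 4, n-BuLi, THF, −78 °C; then 3, −78 → −20 °C; poured into cold 1 M aq. HCl
Reagents that add atoms: none
Why: Weinreb ketone synthesis, in which acetylide 5 adds only once because the chelated tetrahedral adduct 6 persists until the cold acidic inverse quench, which releases the ynone while keeping the liberated amine protonated and the methylene between carbonyl and alkene away from base.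

Step 3
Reactants: 7 ynone 6-methyl-1-(trimethylsilyl)hept-5-en-1-yn-3-one
Product: 8 (3S)-6-methyl-1-(trimethylsilyl)hept-5-en-1-yn-3-ol
Conditions: Ru[(S,S)-TsNCHPhCHPhNH](p-cymene) (1 mol %), i-PrOH, rt
Reagents that add atoms: none
Why: Noyori asymmetric transfer hydrogenation of an α,β-acetylenic ketone, in which the Ru–H/N–H pair reduces one carbonyl face with the alkynyl group in the site an aryl ring takes in aryl ketones, so the (S,S)-catalyst should give the S carbinol, and the base-free amido complex avoids isomerising the skipped enone.

Step 4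
Reactants: 8 (3S)-6-methyl-1-(trimethylsilyl)hept-5-en-1-yn-3-ol
Product: 9 tert-butyldimethyl{[(3S)-6-methyl-1-(trimethylsilyl)hept-5-en-1-yn-3-yl]oxy}silane
Conditions: TBSCl, imidazole, DMF, rt
Reagents that add atoms: tert-butyldimethylsilyl chloride, CC(C)(C)[Si](C)(C)Cl
Why: Imidazole-promoted silylation of a secondary alcohol leaves the stereocentre untouched, masks the hydroxyl towards Me3Al and the later Mitsunobu step, and is done before C-desilylation to avoid handling the volatile free enynol.

Step 5
Reactants: 9 tert-butyldimethyl{[(3S)-6-methyl-1-(trimethylsilyl)hept-5-en-1-yn-3-yl]oxy}silane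
Product: 10 (3S)-3-(tert-butyldimethylsilyloxy)-6-methylhept-5-en-1-yne
Conditions: K2CO3 (cat.), MeOH, rt
Reagents that add atoms: none
Why: Methoxide-mediated protodesilylation cleaves the alkynyl C–SiMe3 bond selectively because the acetylide is a good leaving group on silicon, while the hindered secondary TBS ether is inert to K2CO3 in methanol.

Step 6
Reactants: 10 (3S)-3-(tert-butyldimethylsilyloxy)-6-methylhept-5-en-1-yne; 11 trimethylaluminium; 12 formaldehyde (used as paraformaldehyde)
Product: 15 (2E,4S)-4-(tert-butyldimethylsilyloxy)-3,7-dimethylocta-2,6-dien-1-ol, via alkenyldimethylalane 13 (not isolated), via lithium alkenyl(butyl)dimethylaluminate 14 (not isolated)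
Conditions: Me3Al (3 equiv), Cp2ZrCl2 (0.25 equiv), H2O (1 equiv), CH2Cl2, −23 → 0 °C; volatiles removed in vacuo; n-BuLi, THF/hexane, −78 °C; (CH2O)n, −78 °C → rt; aq. KNaC4H4O6 (potassium sodium tartrate)
Reagents that add atoms: none
Why: A methylzirconocene species formed from Me3Al and Cp2ZrCl2 delivers CH3 and metal syn across the C2'≡C3' triple bond of 10, methyl to the internal C3' and metal to the terminal C2', and exchange of zirconium for aluminium leaves alkenylalane 13; n-BuLi then forms aluminate 14, whose alkenyl carbon attacks formaldehyde with retention to make the C1'–C2' bond. The closest known reaction type is the Negishi zirconium-catalysed methylalumination of terminal alkynes with hydroxymethylation of the ate complex, the standard entry to E-3-methylalk-2-en-1-ols, used here in its water-accelerated form, which has been applied to silyl ethers of secondary propargylic alcohols. No ring is closed and no stereocentre is created; only the C2'=C3' geometry is set, and it must be E because the addition is syn and both transmetalation and C–C bond formation retain configuration at C2', so C1' ends cis to the new methyl and trans to C4'. The step needs regioselectivity (methyl to C3') and chemoselectivity (alkyne over the C6'=C7' alkene): the metal prefers the unhindered terminal carbon, the bulky and weakly basic silyl ether oxygen limits coordination to aluminium that could divert the regiochemistry, and unactivated trisubstituted alkenes do not react with this reagent. The C4' centre is neither acidic nor β to the metal and should be carried through unchanged.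

Step 7
Reactants: 16 2'-hydroxy-6'-methylacetophenone [1-(2-hydroxy-6-methylphenyl)ethanone]
Product: 17 coumarin 4-hydroxy-5-methyl-2H-chromen-2-one
Conditions: NaH, (EtO)2CO, toluene, 100 °C; then aq. HCl
Reagents that add atoms: diethyl carbonate, CCOC(=O)OCC
Why: Base-mediated condensation of an o-hydroxyacetophenone with diethyl carbonate is the classical 4-hydroxycoumarin synthesis, the carbonate carbon becoming C2 bonded to the phenol oxygen and to the former acetyl methyl carbon, which closes the pyranone ring and places the aryl methyl at C5.

Step 8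
Reactants: 15 (2E,4S)-4-(tert-butyldimethylsilyloxy)-3,7-dimethylocta-2,6-dien-1-ol; 17 coumarin 4-hydroxy-5-methyl-2H-chromen-2-one
Product: 19 coumarin ether 4-{[(2E,4S)-4-(tert-butyldimethylsilyloxy)-3,7-dimethylocta-2,6-dien-1-yl]oxy}-5-methyl-2H-chromen-2-one, via alkoxyphosphonium coumarinolate 18 (not isolated)
Conditions: PPh3, DIAD, THF, 0 °C → rt
Reagents that add atoms: none
Why: Mitsunobu etherification, in which the acidic 4-hydroxycoumarin protonates the PPh3–DIAD betaine and its O4 displaces Ph3P=O from the primary allylic alkoxyphosphonium ion 18 by SN2 at C1', the hindered trisubstituted C3' end disfavouring allylic transposition, so the E-alkene and C4' are unaffected.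

Step 9
Reactants: 19 coumarin ether 4-{[(2E,4S)-4-(tert-butyldimethylsilyloxy)-3,7-dimethylocta-2,6-dien-1-yl]oxy}-5-methyl-2H-chromen-2-one
Product: 20 hydroperoxide 4-{[(2E,4S,6S)-4-(tert-butyldimethylsilyloxy)-6-hydroperoxy-3,7-dimethylocta-2,7-dien-1-yl]oxy}-5-methyl-2H-chromen-2-one
Conditions: O2, 5,10,15,20-tetraphenylporphyrin (cat.), visible light (>500 nm), CH2Cl2, −20 °C; HPLC separation from the 6'R epimer
Reagents that add atoms: oxygen, O=O
Why: Schenck ene reaction, in which sensitised singlet oxygen attacks the electron-rich trialkyl C6'=C7' alkene (C2'=C3' is deactivated by two allylic C–O bonds and shielded by the OTBS group, and the coumarin C3=C4 bond is electron-poor), takes a hydrogen from a geminal methyl group and bonds oxygen to C6' with shift of the double bond to C7'=C8', the bulky C4' substituent disfavouring abstraction from C5'; the remote C4' centre is not expected to bias the faces, so the 6'S configuration is obtained by separating the two C6' epimers and not by induction.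

Step 10
Reactants: 20 hydroperoxide 4-{[(2E,4S,6S)-4-(tert-butyldimethylsilyloxy)-6-hydroperoxy-3,7-dimethylocta-2,7-dien-1-yl]oxy}-5-methyl-2H-chromen-2-one
Product: 21 target 4-{[(2E,4S,6S)-6-hydroperoxy-4-hydroxy-3,7-dimethylocta-2,7-dien-1-yl]oxy}-5-methyl-2H-chromen-2-one
Conditions: HF·pyridine, pyridine, THF, 0 °C → rt
Reagents that add atoms: none
Why: Fluoride-driven Si–O cleavage with pyridine-buffered HF is only mildly acidic, which avoids the base-induced Kornblum–DeLaMare dehydration of the secondary hydroperoxide and should leave the lactone, the allyl aryl ether and both stereocentres untouched.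

**Compound list**

1 | 4-methylpent-3-enoic acid (pyroterebic acid) | CC(C)=CCC(=O)O | starting material
2 | 1-(4-methylpent-3-enoyl)-1H-imidazole | CC(C)=CCC(=O)n1ccnc1 | intermediate (not isolated)
3 | N-methoxy-N,4-dimethylpent-3-enamide | CC(C)=CCC(=O)N(C)OC | intermediate
4 | ethynyltrimethylsilane | C#C[Si](C)(C)C | starting material
5 | lithium (trimethylsilyl)acetylide | [Li+].[C-]#C[Si](C)(C)C | intermediate (not isolated)
6 | lithium 3-[methoxy(methyl)amino]-6-methyl-1-(trimethylsilyl)hept-5-en-1-yn-3-olate (racemic at C3) | [Li+].CC(C)=CCC([O-])(N(C)OC)C#C[Si](C)(C)C | intermediate (not isolated)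
7 | 6-methyl-1-(trimethylsilyl)hept-5-en-1-yn-3-one | CC(C)=CCC(=O)C#C[Si](C)(C)C | intermediate
8 | (3S)-6-methyl-1-(trimethylsilyl)hept-5-en-1-yn-3-ol | CC(C)=CC[C@H](O)C#C[Si](C)(C)C | intermediate
9 | tert-butyldimethyl{[(3S)-6-methyl-1-(trimethylsilyl)hept-5-en-1-yn-3-yl]oxy}silane | CC(C)=CC[C@H](O[Si](C)(C)C(C)(C)C)C#C[Si](C)(C)C | intermediate
10 | (3S)-3-(tert-butyldimethylsilyloxy)-6-methylhept-5-en-1-yne | CC(C)=CC[C@H](O[Si](C)(C)C(C)(C)C)C#C | intermediate
11 | trimethylaluminium | C[Al](C)C | starting material
12 | formaldehyde (used as paraformaldehyde) | C=O | starting material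
13 | [(1E,3S)-3-(tert-butyldimethylsilyloxy)-2,6-dimethylhepta-1,5-dien-1-yl]dimethylalane | CC(C)=CC[C@H](O[Si](C)(C)C(C)(C)C)/C(C)=C/[Al](C)C | intermediate (not isolated)
14 | lithium butyl[(1E,3S)-3-(tert-butyldimethylsilyloxy)-2,6-dimethylhepta-1,5-dien-1-yl]dimethylaluminate | [Li+].CC(C)=CC[C@H](O[Si](C)(C)C(C)(C)C)/C(C)=C/[Al-](C)(C)CCCC | intermediate (not isolated)
15 | (2E,4S)-4-(tert-butyldimethylsilyloxy)-3,7-dimethylocta-2,6-dien-1-ol | CC(C)=CC[C@H](O[Si](C)(C)C(C)(C)C)/C(C)=C/CO | intermediate
16 | 1-(2-hydroxy-6-methylphenyl)ethanone | CC(=O)c1c(C)cccc1O | starting material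
17 | 4-hydroxy-5-methyl-2H-chromen-2-one | Cc1cccc2oc(=O)cc(O)c12 | intermediate
18 | {[(2E,4S)-4-(tert-butyldimethylsilyloxy)-3,7-dimethylocta-2,6-dien-1-yl]oxy}triphenylphosphonium 5-methyl-2-oxo-2H-chromen-4-olate | CC(C)=CC[C@H](O[Si](C)(C)C(C)(C)C)/C(C)=C/CO[P+](c1ccccc1)(c1ccccc1)c1ccccc1.Cc1cccc2oc(=O)cc([O-])c12 | intermediate (not isolated)
19 | 4-{[(2E,4S)-4-(tert-butyldimethylsilyloxy)-3,7-dimethylocta-2,6-dien-1-yl]oxy}-5-methyl-2H-chromen-2-one | CC(C)=CC[C@H](O[Si](C)(C)C(C)(C)C)/C(C)=C/COc1cc(=O)oc2cccc(C)c12 | intermediate
20 | 4-{[(2E,4S,6S)-4-(tert-butyldimethylsilyloxy)-6-hydroperoxy-3,7-dimethylocta-2,7-dien-1-yl]oxy}-5-methyl-2H-chromen-2-one | C=C(C)[C@H](C[C@H](O[Si](C)(C)C(C)(C)C)/C(C)=C/COc1cc(=O)oc2cccc(C)c12)OO | intermediate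
21 | 4-{[(2E,4S,6S)-6-hydroperoxy-4-hydroxy-3,7-dimethylocta-2,7-dien-1-yl]oxy}-5-methyl-2H-chromen-2-one | C=C(C)[C@H](C[C@H](O)/C(C)=C/COc1cc(=O)oc2cccc(C)c12)OO | target

**Count and risks**

Total step count: 10. Longest linear sequence: 9 steps (steps 1–6, then 8–10); step 7 is a one-step side branch.

Step 6. The methylalumination may be slowed next to the silyloxy-bearing carbon or lose regiocontrol (methyl delivered to C2'), and capture of the aluminate by slowly depolymerising paraformaldehyde may be incomplete, leaving protonated alkene. The fallback builds the same two bonds in the reverse order and sets out from 10. Deprotonation (n-BuLi, THF, −78 °C) and addition to (CH2O)n should give (4S)-4-(tert-butyldimethylsilyloxy)-7-methyloct-6-en-2-yn-1-ol F1. Hydroxyl-directed trans-hydroalumination with NaAlH2(OCH2CH2OCH3)2 in THF at 0 °C, followed by I2 at −78 °C, should give (2Z,4S)-4-(tert-butyldimethylsilyloxy)-3-iodo-7-methylocta-2,6-dien-1-ol F2. Its regiochemistry and geometry are fixed by the cyclic alkoxyaluminate, which keeps the metal on C3' cis to C1'. Negishi methylation (MeZnCl, Pd(PPh3)4 as the zerovalent palladium catalyst, THF) replaces iodine by methyl with retention and comes back to the route at 15.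

Step 9. Oxygen is delivered without facial control at C6', hydrogen abstraction from C5' competes and gives the tertiary hydroperoxide, and the two C6' epimers may co-elute or rearrange by allylic peroxyl shift during prolonged chromatography. The fallback sets out from 20 as the unseparated epimer mixture. Treatment with 2-methoxypropene and catalytic pyridinium p-toluenesulfonate in CH2Cl2 at 0 °C should convert the hydroperoxides into their less polar, more robust peroxyketals, which are then separated. The wanted diastereomer is 4-{[(2E,4S,6S)-4-(tert-butyldimethylsilyloxy)-6-[(2-methoxypropan-2-yl)peroxy]-3,7-dimethylocta-2,7-dien-1-yl]oxy}-5-methyl-2H-chromen-2-one F3. Mild hydrolysis (AcOH, THF, H2O, rt) releases the hydroperoxide and comes back to the route at 20 as a single epimer.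

Step 8. The coumarin anion is ambident: alkylation at C3 or at the lactone carbonyl oxygen (giving a 2-alkoxychromone) may compete with O4 alkylation, the more so because the peri 5-methyl group crowds O4, and the allylic phosphonium ion may be attacked with transposition. The fallback replaces redox activation by a classical alkylation and sets out from 15. Appel bromination (CBr4, PPh3, CH2Cl2, 0 °C) should give tert-butyl{[(2E,4S)-1-bromo-3,7-dimethylocta-2,6-dien-4-yl]oxy}dimethylsilane F4. Alkylation of the caesium salt of 17 (Cs2CO3, DMF, 0 °C), where the dissociated oxygen anion in a dipolar aprotic solvent favours O-alkylation, comes back to the route at 19.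

Further compounds
F1 | step 6 | (4S)-4-(tert-butyldimethylsilyloxy)-7-methyloct-6-en-2-yn-1-ol | CC(C)=CC[C@H](O[Si](C)(C)C(C)(C)C)C#CCO
F2 | step 6 | (2Z,4S)-4-(tert-butyldimethylsilyloxy)-3-iodo-7-methylocta-2,6-dien-1-ol | CC(C)=CC[C@H](O[Si](C)(C)C(C)(C)C)/C(I)=C/CO
F3 | step 9 | 4-{[(2E,4S,6S)-4-(tert-butyldimethylsilyloxy)-6-[(2-methoxypropan-2-yl)peroxy]-3,7-dimethylocta-2,7-dien-1-yl]oxy}-5-methyl-2H-chromen-2-one | C=C(C)[C@H](C[C@H](O[Si](C)(C)C(C)(C)C)/C(C)=C/COc1cc(=O)oc2cccc(C)c12)OOC(C)(C)OC
F4 | step 8 | tert-butyl{[(2E,4S)-1-bromo-3,7-dimethylocta-2,6-dien-4-yl]oxy}dimethylsilane | CC(C)=CC[C@H](O[Si](C)(C)C(C)(C)C)/C(C)=C/CBr
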